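## Structural features

The target is a flavonol: a carbocyclic ring A and a 4-pyranone ring C share the C4a–C8a bond, and a 3,4-dioxygenated phenyl ring B is joined to C2 by a single bond. It has no stereocentre, so nothing stereochemical has to be set or preserved. Five oxygens sit on the periphery (C3, C5, C7, C3', C4'); four are hydrogen sulfate esters, and only the C5 hydroxyl, locked in a six-membered hydrogen bond to the C4 carbonyl, is free. The sulfate monoesters are the fragile groups: strongly acidic, prone to acid-catalysed hydrolysis, water-soluble, and unfit for silica chromatography or for any organometallic step, so they must come last. The free catechol of the unsulfated flavonol is in addition sensitive to base and air. The real difficulty is therefore the oxygenation pattern and its differentiation: ring A must carry oxygen at C5 and C7 only, and four of five hydroxyls must be sulfated while the fifth is spared. The key step exploits the 1,3-relation of the C5 and C7 oxygens on the four ring A carbons C5–C8 that are not shared with ring C: these four carbons are a 1,1,3-trioxygenated butadiene, and the C4a–C8a bond is the C5=C6 double bond of a preformed 2-aryl-3-oxy-4-pyranone. The atom mapping was checked: pyranone C5 (sulfinyl-bearing) becomes C4a and C6 becomes C8a, and bonding of the diene CH2 terminus to C6 puts oxygen on C5 and C7, so the structures of both cycloaddition partners and of the cycloaddition product are consistent with the target and need no correction.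

## Logic of the disconnections

20 to 18: the four O–S bonds at O3, O7, O3' and O4' are cut. Sulfates tolerate none of the earlier chemistry, so they go on last. The gain is an uncharged, organic-soluble pentahydroxy compound. The forward step must sulfate four hydroxyls and leave the hydrogen-bonded O5–H alone; the product is first held as salt 19 and then brought to the acid form.

18 to 17: the three O–CH2Ph bonds at O3, O3' and O4' are cut. These three oxygens are not made in the ring-forming step and need a mask that survives strong base, silyl reagents and heat and falls under neutral conditions. The demand is that hydrogenolysis leave the C2=C3 bond intact and that 17 be free of sulfur residues.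

17 to 10 and 14: the C4a–C5 and C8–C8a bonds are cut, which removes ring A completely. The reason is the match between the C5/C7 oxygens and a 1,1,3-trioxygenated diene. The gain is a monocyclic pyranone and a four-carbon diene, with the 5- and 7-hydroxyls arriving unprotected. The forward step must be regioselective, must eliminate the activating group from 15 across C4a–C8a to give 16, and must aromatise.

10 to 5 and 7: the C2–C3 bond and the O1–C6 bond are cut. Compound 5 already holds the sulfinyl group and the future C6, so the pyranone is closed with its activating group in place. The alternative of functionalising C5 of a finished pyranone by electrophilic iodination, C–S coupling and oxidation was set aside. The catechol diether ring would compete for the electrophile, and three steps would be spent on one substituent. The demand is C-acylation of enolate 8 and 6-endo closure of 9 with loss of the amine.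

5 to 4: the C5=C6 bond is cut, removing a one-carbon aminomethylene unit. The demand is that condensation occur at the methylene between carbonyl and sulfinyl and not at the one next to the benzyloxy group.

4 to 1 and 2: the bond between the carbonyl carbon and the sulfinylmethyl carbon is cut. This is an ester acylation of carbanion 3, and both partners are commercial. The demand is a second equivalent of 3 to absorb the acidic product.

7 to 6: the C–Cl bond is cut; this is activation of a commercial acid.

14 to 12 to 11: two O–Si bonds are cut in turn. The diene is the bis-silyl dienol ether of a commercial β-keto ester, made via dienolate 13. The demand is exclusion of moisture and use of the diene soon after it is made.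

## Other disconnections considered

Alternative 1: The cut is the C4a–C5 bond of ring A, which unravels ring A into the linear 3,5,7-triketo ester A1 carrying the benzyloxy-substituted cinnamoyl end. Forward, Mg(OMe)2 in methanol would hold the chain as a chelated polyenolate so that chain carbon 6 attacks the ester carbonyl (Claisen closure), giving the acylphloroglucinol chalcone A2.
- In its favour: the three ring A oxygens appear at once without protecting groups, and no sulfur enters the synthesis. Ring A is formed symmetric, so no regiochemical question exists; on this point it is better than the chosen plan, whose regiochemistry rests on matched polarity. The Claisen folding of triketo esters to acylphloroglucinols is an established reaction type, which is also better than an untested cycloaddition.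
- Against it here: A1 is a labile poly-β-carbonyl compound that must be built by polyanion acylation and cannot be stored. It can fold in other ways (aldol closure to a resorcylate, lactonisation to a 4-hydroxy-2-pyranone), and its enol ether enone is a Michael acceptor for its own enolates. A2 still lacks ring C, so an oxa-Michael closure and a dehydrogenation would have to be run beside an unprotected, very nucleophilic phloroglucinol ring before 17 is reached.
- Comparison: both plans meet at 17 with the 5- and 7-hydroxyls free, and the step counts would be about equal. The alternative is stronger in precedent for its key step. The chosen plan is stronger in that the C2=C3 oxidation level is present from the start and ring C never has to be closed oxidatively.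

Alternative 2: The cut removes both bonds from ring A to ring C, O1–C8a and C4–C4a, together with O1–C2. Forward, CsF in acetonitrile would release the aryne from the silyl triflate A3. The carboxylate of the arylpropiolic acid A4 adds to the aryne carbon remote from the flanking benzyloxy group, and the aryl anion attacks the acyl carbon (formal insertion into the C–O bond of the acid). The resulting ortho-acyl phenoxide then adds 6-endo to the ynone to give the flavone A5.
- In its favour: three bonds and ring C form in one flask from two fragments of similar size, and no sulfur is used. The regiochemistry is set reliably by the alkoxy group next to the aryne (equal to the chosen plan). The reaction type is established for arynes and carboxylic acids (better than the chosen plan in precedent).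
- Against it here: A5 has no oxygen at C3, and that oxygen, which must later carry a sulfate, would need a separate C–H oxidation of an electron-rich flavone. A3 is itself a multistep target, and the phenoxide may close 5-exo to an aurone. All four benzyl ethers are alike, so nothing is gained in differentiation (equal, since in both plans the 5-hydroxyl is distinguished only at the sulfation stage).
- Comparison: the alternative is more convergent at its key step and mechanistically safer. It would be longer overall by the steps to A3 and the C3 oxidation. Structurally the chosen plan is more direct because the C3 oxygen is carried in the pyranone.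

Alternative 3: The cut is O1–C8a alone; ring C is closed onto a ring A that is bought as a trifluorobenzoyl group. Forward, K2CO3 in DMF would turn the 1,3-diketone A6 into its enolate, whose oxygen displaces an ortho fluorine by addition–elimination and gives the difluorochromone A7. The fluorines at C7 and C5, both activated by the C4 carbonyl, would then be exchanged for benzyloxy groups to give A8, and hydrogenolysis would lead to 18.
- In its favour: every step is of a known type (better than the chosen plan). The two ortho fluorines are equivalent, so the closure has no regiochemical issue (better). The C3 oxygen is in place from the start (equal). The step count would be equal or slightly lower.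
- Against it here: the ring A oxygens are introduced after the skeleton by two further substitutions, the second slowed by the donor installed in the first. Alkoxide can also attack C2 and open ring C. The 5-hydroxyl is never obtained free at the chromone stage.
- Comparison: for reaching 18 this is probably the most dependable of the four plans. The chosen plan is kept because ring A is built with both oxygens already on it and the 5-hydroxyl arrives free in one ring-forming operation, with no carbon–oxygen bond formation on ring A afterwards. The price is an untested cycloaddition.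

Key step: step 7

Assumption: the target is taken in the neutral fourfold hydrogen sulfate form drawn; it is released cold from its salt and is best stored as a salt, because free aryl hydrogen sulfates hydrolyse slowly.

Assumption: where a double-bond geometry has no consequence for the route (5, 8, 9, 12, 13, 14) one isomer is drawn, and racemates are drawn as one enantiomer.

## Steps

Step 1
Reactants: 1 1-methyl-4-(methylsulfinyl)benzene (methyl 4-methylphenyl sulfoxide, racemic); 2 methyl 2-(benzyloxy)acetate
Product: 4 1-(benzyloxy)-3-[(4-methylphenyl)sulfinyl]propan-2-one (racemic at sulfur), via lithiated sulfoxide 3 (not isolated)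
Conditions: 1 (2.1 equiv), LiN(iPr)2 (2.1 equiv), THF, −78 °C; then 2 (1.0 equiv), −78 → 0 °C; aq NH4Cl
Reagents that add atoms: none
Why: Claisen-type acylation of an α-sulfinyl carbanion by an ester, the standard entry to β-keto sulfoxides; the second equivalent of 3 deprotonates the more acidic product, which as its enolate is protected from a second addition.

Step 2
Reactants: 4 1-(benzyloxy)-3-[(4-methylphenyl)sulfinyl]propan-2-one
Product: 5 (3Z)-1-(benzyloxy)-4-(dimethylamino)-3-[(4-methylphenyl)sulfinyl]but-3-en-2-one
Conditions: Me2NCH(OMe)2 (1.5 equiv), toluene, 60 °C
Reagents that add atoms: N,N-dimethylformamide dimethyl acetal, COC(OC)N(C)C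
Why: Condensation of an active methylene with a formamide acetal; the CH2 between carbonyl and sulfinyl is far more acidic than the CH2 next to the benzyloxy group, so the aminomethylene carbon (future C6 of the pyranone) is placed there, and the push–pull double bond is configurationally labile.

Step 3
Reactants: 6 3,4-bis(benzyloxy)benzoic acid
Product: 7 3,4-bis(benzyloxy)benzoyl chloride
Conditions: (COCl)2, DMF (cat.), CH2Cl2, 0 °C → rt; evaporation, used crude
Reagents that add atoms: oxalyl chloride, ClC(=O)C(=O)Cl
Why: Acid chloride formation through the catalytic chloroiminium species; benzyl ethers are inert and the volatile by-products leave on evaporation.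

Step 4
Reactants: 5 (3Z)-1-(benzyloxy)-4-(dimethylamino)-3-[(4-methylphenyl)sulfinyl]but-3-en-2-one; 7 3,4-bis(benzyloxy)benzoyl chloride
Product: 10 3-(benzyloxy)-2-[3,4-bis(benzyloxy)phenyl]-5-[(4-methylphenyl)sulfinyl]-4H-pyran-4-one (racemic at sulfur), via lithium enolate 8 (not isolated), via enaminone diketone 9 (not isolated)
Conditions: LiN(SiMe3)2 (2.1 equiv), THF, −78 °C; 7 (1.05 equiv), −78 → 0 °C; then CF3CO2H, CH2Cl2, rt
Reagents that add atoms: none
Why: Kinetic deprotonation of 5 is possible only at the CH2 next to the benzyloxy group, and C-acylation of enolate 8 gives the 1,3-diketone 9, held as its enolate by the second equivalent of base; on acidification the enol oxygen of the aroyl carbonyl adds to the aminomethylene carbon and dimethylamine is lost (6-endo addition–elimination), the established enaminone acylation–cyclisation route to 4-pyranones.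

Step 5
Reactants: 11 methyl 3-oxobutanoate (methyl acetoacetate)
Product: 12 methyl (2E)-3-(trimethylsilyloxy)but-2-enoate
Conditions: Me3SiCl, Et3N, hexane, rt; filtration, distillation
Reagents that add atoms: chlorotrimethylsilane, C[Si](C)(C)Cl
Why: O-silylation of the enol of a β-keto ester under soft enolisation; the geometry of the new double bond does not matter because it becomes a single bond of the diene.

Step 6
Reactants: 12 methyl (2E)-3-(trimethylsilyloxy)but-2-enoate
Product: 14 (1Z)-1-methoxy-1,3-bis(trimethylsilyloxy)buta-1,3-diene, via lithium dienolate 13 (not isolated)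
Conditions: LiN(iPr)2, THF, −78 °C; Me3SiCl, −78 °C → rt; filtration under argon, distillation
Reagents that add atoms: chlorotrimethylsilane, C[Si](C)(C)Cl
Why: γ-Deprotonation gives the extended ester enolate 13, which the hard silyl chloride captures on oxygen to give the 1,1,3-trioxygenated diene; the ketene acetal geometry is irrelevant to the cycloaddition outcome, and the moisture-sensitive diene is used freshly distilled.

Step 7
Reactants: 10 3-(benzyloxy)-2-[3,4-bis(benzyloxy)phenyl]-5-[(4-methylphenyl)sulfinyl]-4H-pyran-4-one; 14 (1Z)-1-methoxy-1,3-bis(trimethylsilyloxy)buta-1,3-diene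
Product: 17 3-(benzyloxy)-2-[3,4-bis(benzyloxy)phenyl]-5,7-dihydroxy-4H-chromen-4-one, via cis-fused cycloadduct 15 (not isolated), via dihydrochromenone 16 (not isolated)
Conditions: 14 (3 equiv), toluene, 100 °C, sealed tube, Ar; then 1 M HCl, THF, rt
Reagents that add atoms: none
Why: Proposed new method: the carbonyl and sulfinyl groups of 10 both make C6 the electrophilic end of the C5=C6 bond, so the CH2 terminus of the electron-rich diene 14 should bond there (C8–C8a) and the ketene acetal carbon to the sulfinyl-bearing C5 (C4a–C5), in a concerted but asynchronous [4+2] cycloaddition or, at the polar limit, a Michael addition followed by ring closure of the α-sulfinyl enolate onto the oxocarbenium ion, both of which give the same connectivity. The closest known reaction type is the Diels–Alder reaction of 1,3-bis(silyloxy)dienes with halo- or sulfinylquinones and with 3-acylchromones followed by elimination to phenols; a monocyclic 4-pyranone has not been used as the dienophile. Ring A is closed as a six-membered carbocycle in the cycloaddition mode, both new bonds forming on one face of the dienophile, which makes 15 cis-fused with the sulfinyl group syn to H-8a. That geometry allows thermal syn-elimination of 4-methylbenzenesulfenic acid at the reaction temperature, C8a–H being the only β-hydrogen, and restores the C4a=C8a bond in 16. Acid then removes methanol from C5 and C8 by 1,4-elimination and cleaves the silyl ethers, so ring A aromatises to the 5,7-diol with the 5-hydroxyl hydrogen-bonded to the C4 carbonyl. The stereocentres at C4a, C5 and C8a are transient and the one at sulfur is lost, so no stereocontrol is needed. The step needs regioselectivity (oxygen on C5 and C7, not C6 and C8), secured by pairing the nucleophilic diene terminus with the carbon β to both activating groups, and site selectivity for C5=C6 over C2=C3, secured by the sulfinyl activation and by the aryl and benzyloxy donors that deactivate and shield C2=C3. Excess diene is used because it also traps the sulfenic acid.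

Step 8
Reactants: 17 3-(benzyloxy)-2-[3,4-bis(benzyloxy)phenyl]-5,7-dihydroxy-4H-chromen-4-one
Product: 18 2-(3,4-dihydroxyphenyl)-3,5,7-trihydroxy-4H-chromen-4-one (quercetin)
Conditions: H2 (1 atm), 10% Pd/C, THF–MeOH, rt
Reagents that add atoms: none
Why: Hydrogenolysis of benzyl aryl ethers and of the benzyl enol ether on palladium; the C2=C3 bond of a flavonol is not reduced under one atmosphere of hydrogen at room temperature, provided 17 has been freed of the sulfur by-products of step 7.

Step 9
Reactants: 18 2-(3,4-dihydroxyphenyl)-3,5,7-trihydroxy-4H-chromen-4-one
Product: 20 quercetin 3,7,3',4'-tetra-O-sulfate (2-[3,4-bis(sulfooxy)phenyl]-5-hydroxy-4-oxo-4H-chromene-3,7-diyl bis(hydrogen sulfate)), via tetrakis(triethylammonium) salt 19 (not isolated)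
Conditions: SO3·NEt3 (10 equiv), N,N-dimethylacetamide, 65 °C; then Dowex 50W (H+ form), H2O, 0 °C; lyophilisation
Reagents that add atoms: sulfur trioxide–triethylamine complex, CC[N+](CC)(CC)S(=O)(=O)[O-]
Why: O-sulfation of the phenolic and enolic hydroxyls by an amine complex of sulfur trioxide; the 5-hydroxyl, tied in a six-membered hydrogen bond to the C4 carbonyl and flanked by it, is the least nucleophilic and should stay free with a limited excess of reagent, and cold cation exchange turns salt 19 into the hydrogen sulfate form.

## Compound list

1 | 1-methyl-4-(methylsulfinyl)benzene (racemic) | Cc1ccc(cc1)S(C)=O | starting material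
2 | methyl 2-(benzyloxy)acetate | COC(=O)COCc1ccccc1 | starting material
3 | {[(4-methylphenyl)sulfinyl]methyl}lithium | [Li]CS(=O)c1ccc(C)cc1 | intermediate (not isolated)
4 | 1-(benzyloxy)-3-[(4-methylphenyl)sulfinyl]propan-2-one (racemic) | Cc1ccc(cc1)S(=O)CC(=O)COCc1ccccc1 | intermediate
5 | (3Z)-1-(benzyloxy)-4-(dimethylamino)-3-[(4-methylphenyl)sulfinyl]but-3-en-2-one (racemic at sulfur) | CN(C)/C=C(\S(=O)c1ccc(C)cc1)C(=O)COCc1ccccc1 | intermediate
6 | 3,4-bis(benzyloxy)benzoic acid | OC(=O)c1ccc(OCc2ccccc2)c(OCc2ccccc2)c1 | starting material
7 | 3,4-bis(benzyloxy)benzoyl chloride | ClC(=O)c1ccc(OCc2ccccc2)c(OCc2ccccc2)c1 | intermediate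
8 | lithium (1Z,3Z)-1-(benzyloxy)-4-(dimethylamino)-3-[(4-methylphenyl)sulfinyl]buta-1,3-dien-2-olate | CN(C)/C=C(\S(=O)c1ccc(C)cc1)/C(O[Li])=C/OCc1ccccc1 | intermediate (not isolated)
9 | (4Z)-2-(benzyloxy)-1-[3,4-bis(benzyloxy)phenyl]-5-(dimethylamino)-4-[(4-methylphenyl)sulfinyl]pent-4-ene-1,3-dione (formed as its lithium enolate; mixture of stereoisomers at C2 and sulfur) | CN(C)/C=C(\S(=O)c1ccc(C)cc1)C(=O)C(OCc1ccccc1)C(=O)c1ccc(OCc2ccccc2)c(OCc2ccccc2)c1 | intermediate (not isolated)
10 | 3-(benzyloxy)-2-[3,4-bis(benzyloxy)phenyl]-5-[(4-methylphenyl)sulfinyl]-4H-pyran-4-one (racemic at sulfur) | Cc1ccc(cc1)S(=O)c1coc(-c2ccc(OCc3ccccc3)c(OCc3ccccc3)c2)c(OCc2ccccc2)c1=O | intermediate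
11 | methyl 3-oxobutanoate | COC(=O)CC(C)=O | starting material
12 | methyl (2E)-3-(trimethylsilyloxy)but-2-enoate | C/C(O[Si](C)(C)C)=C\C(=O)OC | intermediate
13 | lithium (1E)-1-methoxy-3-(trimethylsilyloxy)buta-1,3-dien-1-olate | CO/C(O[Li])=C/C(=C)O[Si](C)(C)C | intermediate (not isolated)
14 | (1Z)-1-methoxy-1,3-bis(trimethylsilyloxy)buta-1,3-diene | CO/C(O[Si](C)(C)C)=C/C(=C)O[Si](C)(C)C | intermediate
15 | 3-(benzyloxy)-2-[3,4-bis(benzyloxy)phenyl]-5-methoxy-4a-[(4-methylphenyl)sulfinyl]-5,7-bis(trimethylsilyloxy)-4a,5,8,8a-tetrahydro-4H-chromen-4-one (racemic, cis-fused, sulfinyl group syn to H-8a; mixture at C5 and sulfur) | COC1(O[Si](C)(C)C)C=C(O[Si](C)(C)C)C[C@H]2OC(-c3ccc(OCc4ccccc4)c(OCc4ccccc4)c3)=C(OCc3ccccc3)C(=O)[C@@]12S(=O)c1ccc(C)cc1 | intermediate (not isolated)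
16 | 3-(benzyloxy)-2-[3,4-bis(benzyloxy)phenyl]-5-methoxy-5,7-bis(trimethylsilyloxy)-5,8-dihydro-4H-chromen-4-one (racemic) | COC1(O[Si](C)(C)C)C=C(O[Si](C)(C)C)CC2=C1C(=O)C(OCc3ccccc3)=C(-c3ccc(OCc4ccccc4)c(OCc4ccccc4)c3)O2 | intermediate (not isolated)
17 | 3-(benzyloxy)-2-[3,4-bis(benzyloxy)phenyl]-5,7-dihydroxy-4H-chromen-4-one | O=c1c(OCc2ccccc2)c(-c2ccc(OCc3ccccc3)c(OCc3ccccc3)c2)oc2cc(O)cc(O)c12 | intermediate
18 | 2-(3,4-dihydroxyphenyl)-3,5,7-trihydroxy-4H-chromen-4-one | O=c1c(O)c(-c2ccc(O)c(O)c2)oc2cc(O)cc(O)c12 | intermediate
19 | tetrakis(triethylammonium) salt of quercetin 3,7,3',4'-tetra-O-sulfate | O=c1c(OS(=O)(=O)[O-])c(-c2ccc(OS(=O)(=O)[O-])c(OS(=O)(=O)[O-])c2)oc2cc(OS(=O)(=O)[O-])cc(O)c12.CC[NH+](CC)CC.CC[NH+](CC)CC.CC[NH+](CC)CC.CC[NH+](CC)CC | intermediate (not isolated)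
20 | quercetin 3,7,3',4'-tetra-O-sulfate | O=c1c(OS(=O)(=O)O)c(-c2ccc(OS(=O)(=O)O)c(OS(=O)(=O)O)c2)oc2cc(OS(=O)(=O)O)cc(O)c12 | target

## Step count and least certain steps

Total step count: 9. Longest linear sequence: 6 steps (steps 1, 2, 4, 7, 8 and 9).

Step 7 (key step, proposed new method). Several processes could defeat it.
- Reactivity: donation from the ring oxygen makes the pyranone double bond a weak dienophile, so the diene may decompose before it adds.
- Silyl transfer: the silyl ketene acetal may pass its silyl group to the sulfoxide oxygen and divert the substrate into Pummerer-type chemistry.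
- Ring opening: Michael addition may be followed by opening of ring C through retro-oxa-Michael cleavage instead of ring closure.
- Aromatisation: ring A may lose silanol in place of methanol and so keep a methyl ether at C5.
- Sulfenylation: species derived from the sulfenic acid may sulfenylate the electron-rich ring A.

The fallback gives up the cycloaddition for an Allan–Robinson flavonol synthesis, which is known chemistry; it sets out from 6 and 7 and returns to the route at 17. The ketone partner 2-(benzyloxy)-1-(2,4,6-trihydroxyphenyl)ethan-1-one F1 would come from a Houben–Hoesch acylation of phloroglucinol with 2-(benzyloxy)acetonitrile (ZnCl2, HCl, Et2O, 0 °C; then hot water). Union of 6 and 7 (Et3N, CH2Cl2) would give 3,4-bis(benzyloxy)benzoic anhydride F2. Heating F1 with excess F2 and Et3N at about 160 °C should acylate the phenol, transfer the aroyl group to the methylene carbon and close ring C with loss of water. The ring A ester that remains, chiefly 3-(benzyloxy)-2-[3,4-bis(benzyloxy)phenyl]-5-hydroxy-4-oxo-4H-chromen-7-yl 3,4-bis(benzyloxy)benzoate F3, would be saponified (KOH, aqueous ethanol, reflux) to 17.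

Step 4. The enolate may be acylated on oxygen instead of carbon, and the acid chloride may activate the sulfoxide oxygen and start deoxygenation or Pummerer-type decomposition. The fallback replaces acylation by aldol addition and oxidation; it sets out from 5 and returns at 10. Enolate 8, generated as in step 4, would add to 3,4-bis(benzyloxy)benzaldehyde at −78 °C to give (4Z)-2-(benzyloxy)-1-[3,4-bis(benzyloxy)phenyl]-5-(dimethylamino)-1-hydroxy-4-[(4-methylphenyl)sulfinyl]pent-4-en-3-one F4 as a mixture of diastereomers. Oxidation of the secondary alcohol with Dess–Martin periodinane (CH2Cl2, rt) would give 9, and CF3CO2H would close it to 10 as in the route.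

Step 9. Sulfation may stop short or go on to the 5-hydroxyl, giving mixtures of polyanions that are hard to separate, and sulfate groups may be lost by acid-catalysed hydrolysis during the proton exchange. The fallback uses protected sulfate diesters that can be purified as neutral compounds; it sets out from 18 and returns at 20. Treatment of 18 with 2,2,2-trichloroethyl chlorosulfate (4.4 equiv), Et3N and 4-(dimethylamino)pyridine in THF should give quercetin 3,7,3',4'-tetrakis(2,2,2-trichloroethyl sulfate) F5, purified on silica. Reductive removal of the trichloroethyl groups (Zn, HCO2NH4, MeOH, rt) would give the tetraammonium salt of quercetin 3,7,3',4'-tetra-O-sulfate F6, which cold cation exchange as in step 9 converts into 20.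

Step 8. Traces of sulfur compounds from step 7 may poison the catalyst, and prolonged exposure may begin to reduce ring C. The fallback replaces hydrogenolysis by Lewis-acid dealkylation; it sets out from 17 and returns at 18. BCl3 with pentamethylbenzene as cation scavenger (CH2Cl2, −78 °C) should cleave all three benzyl ethers. It would also cleave a methyl ether at C5, should step 7 have retained one. This fallback makes no new compound (F0).

## Further compounds

F1 | step 7 | 2-(benzyloxy)-1-(2,4,6-trihydroxyphenyl)ethan-1-one | O=C(COCc1ccccc1)c1c(O)cc(O)cc1O
F2 | step 7 | 3,4-bis(benzyloxy)benzoic anhydride | O=C(OC(=O)c1ccc(OCc2ccccc2)c(OCc2ccccc2)c1)c1ccc(OCc2ccccc2)c(OCc2ccccc2)c1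
F3 | step 7 | 3-(benzyloxy)-2-[3,4-bis(benzyloxy)phenyl]-5-hydroxy-4-oxo-4H-chromen-7-yl 3,4-bis(benzyloxy)benzoate | O=C(Oc1cc(O)c2c(c1)oc(-c1ccc(OCc3ccccc3)c(OCc3ccccc3)c1)c(OCc1ccccc1)c2=O)c1ccc(OCc2ccccc2)c(OCc2ccccc2)c1
F4 | step 4 | (4Z)-2-(benzyloxy)-1-[3,4-bis(benzyloxy)phenyl]-5-(dimethylamino)-1-hydroxy-4-[(4-methylphenyl)sulfinyl]pent-4-en-3-one (mixture of diastereomers) | CN(C)/C=C(\S(=O)c1ccc(C)cc1)C(=O)C(OCc1ccccc1)C(O)c1ccc(OCc2ccccc2)c(OCc2ccccc2)c1
F5 | step 9 | quercetin 3,7,3',4'-tetrakis(2,2,2-trichloroethyl sulfate) | O=c1c(OS(=O)(=O)OCC(Cl)(Cl)Cl)c(-c2ccc(OS(=O)(=O)OCC(Cl)(Cl)Cl)c(OS(=O)(=O)OCC(Cl)(Cl)Cl)c2)oc2cc(OS(=O)(=O)OCC(Cl)(Cl)Cl)cc(O)c12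
F6 | step 9 | tetraammonium salt of quercetin 3,7,3',4'-tetra-O-sulfate | O=c1c(OS(=O)(=O)[O-])c(-c2ccc(OS(=O)(=O)[O-])c(OS(=O)(=O)[O-])c2)oc2cc(OS(=O)(=O)[O-])cc(O)c12.[NH4+].[NH4+].[NH4+].[NH4+]
F0 | step 8 | none | none
A1 | alternative 1 | methyl (8Z)-8-(benzyloxy)-9-[3,4-bis(benzyloxy)phenyl]-3,5,7-trioxonon-8-enoate | COC(=O)CC(=O)CC(=O)CC(=O)/C(OCc1ccccc1)=C/c1ccc(OCc2ccccc2)c(OCc2ccccc2)c1
A2 | alternative 1 | (2Z)-2-(benzyloxy)-3-[3,4-bis(benzyloxy)phenyl]-1-(2,4,6-trihydroxyphenyl)prop-2-en-1-one | O=C(c1c(O)cc(O)cc1O)/C(OCc1ccccc1)=C/c1ccc(OCc2ccccc2)c(OCc2ccccc2)c1
A3 | alternative 2 | 3,5-bis(benzyloxy)-2-(trimethylsilyl)phenyl trifluoromethanesulfonate | C[Si](C)(C)c1c(OS(=O)(=O)C(F)(F)F)cc(OCc2ccccc2)cc1OCc1ccccc1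
A4 | alternative 2 | 3-[3,4-bis(benzyloxy)phenyl]prop-2-ynoic acid | OC(=O)C#Cc1ccc(OCc2ccccc2)c(OCc2ccccc2)c1
A5 | alternative 2 | 5,7-bis(benzyloxy)-2-[3,4-bis(benzyloxy)phenyl]-4H-chromen-4-one | O=c1cc(-c2ccc(OCc3ccccc3)c(OCc3ccccc3)c2)oc2cc(OCc3ccccc3)cc(OCc3ccccc3)c12
A6 | alternative 3 | 2-(benzyloxy)-1-[3,4-bis(benzyloxy)phenyl]-3-(2,4,6-trifluorophenyl)propane-1,3-dione | O=C(c1ccc(OCc2ccccc2)c(OCc2ccccc2)c1)C(OCc1ccccc1)C(=O)c1c(F)cc(F)cc1F
A7 | alternative 3 | 3-(benzyloxy)-2-[3,4-bis(benzyloxy)phenyl]-5,7-difluoro-4H-chromen-4-one | O=c1c(OCc2ccccc2)c(-c2ccc(OCc3ccccc3)c(OCc3ccccc3)c2)oc2cc(F)cc(F)c12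
A8 | alternative 3 | 3,5,7-tris(benzyloxy)-2-[3,4-bis(benzyloxy)phenyl]-4H-chromen-4-one | O=c1c(OCc2ccccc2)c(-c2ccc(OCc3ccccc3)c(OCc3ccccc3)c2)oc2cc(OCc3ccccc3)cc(OCc3ccccc3)c12
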